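0.918 of target per other capture product gained over the first 2.00 h of the ochre flask, but 1.33 from there to 3.00 h: this gain ratio s, the selectivity factor, reads as climbing.

- ochre: starting material 0.032 M; first nucleophile 0.16 M; second nucleophile 0.0256 M; the very flask that is asked about, followed so far
- flask: starting material 0.032 M; first nucleophile 0.160 M; second nucleophile 0.0256 M; time 8.0 h

ochre run (percent of the starting material charged)

| time / h | target / % | other capture product / % |
|---|---|---|
| 0.667 | 2.4 | 2.3 |
| 1.33 | 4.5 | 5.3 |
| 2.00 | 6.7 | 7.3 |
| 2.50 | 8.6 | 8.6 |
| 3.00 | 10.3 | 10.0 |

(scatter of a reading: 0.3 percentage points)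



- ratio of target to other capture product at 25 min
- ratio of target to other capture product at 8.0 h
- which of target and other capture product there is more of at 8.0 h

The midpoints of those two stretches lie 1.50 h apart, so s doubles about every 2.78 h, the ratio-doubling time τ, a reading that stays loose under the scatter. Run backwards, s starts near 0.716, so we expect the ratio at 25 min to be about 0.754. Run forwards, the doubling puts s at 5.24 at 8.0 h. If total capture stays steady, other capture product takes the share 1/(1+s), which adds up to 2.81 h of the 8.0 h, so our ratio there is 1.85.

The forecast gave 0.95 and 1.08, with target ahead, holding that “the intrinsic starting ratio is about 0.95”.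

The flask gives 0.787 and 1.79, with target at 28.4% against 15.8%.

    starting material ⇌ intermediate (K = 0.110, k = 0.00140 min⁻¹)
    first nucleophile + intermediate → target (k = 0.800 M⁻¹ min⁻¹)
    second nucleophile + intermediate → other capture product (k = 6.60 M⁻¹ min⁻¹)
    first nucleophile ⇌ dormant form (K = 1.20, k = 0.00320 min⁻¹)
    second nucleophile → decomposed reagent (k = 0.00520 min⁻¹)

By these equations, s follows first nucleophile over second nucleophile, and in this flask that quotient doubles about every 2.59 h between 0.800 h and 4.00 h. The neighbouring flask is charged with 0.044 M of second nucleophile, so we put its starting s at 0.416. Keeping τ, we put its s at 3.05 at 8.0 h, and the same sum gives a ratio of 1.12 there. That neighbouring flask gives 1.04, with target 22.9% and other capture product 22.1%.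

(The runs were generated by integration for an exercise; scatter was added.)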